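**Plan**

1. Atoms are numbered C1 (lactone carbonyl) to C25 (carboxyl carbon); the ring oxygen is O1. The feature used: C17–C18 is the β,β′ bond of the tetrahydrofuran O1–C16–C17–C18–C19 and its two carbons carry a trans O‑acyl/Br pair, the imprint of an anti addition to a C17=C18 alkene. That alkene lies between the two ether carbons C16 and C19, so the ring is a 2,5‑dihydrofuran that ring‑closing metathesis (RCM) of a bis‑allylic ether can close.
2. Cuts (retrosynthetic order): C21=C22 (Wittig); C2=C3 (macrocyclic RCM of a C17 acrylate); C17–O and C18–Br (anti bromo‑acyloxylation); C4–C5 (crotylboration); oxazole (serine condensation); C17=C18 (RCM, closes the dihydrofuran); C15–C16 (glycolate aldol); O1–C16 (alkylation of the tertiary C19 alcohol).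
3. Forward: tertiary allylic alcohol (C18–C21) → glycolate imide → aldol with (S)‑citronellal → dihydrofuran (first ring, step 12) → oxazole (step 14) → enal → bromo acrylate (step 18) → macrolactone (step 20) → side chain (step 27) → deprotection.
4. Stereochemistry: C13 from (S)‑citronellal; C19 from Sharpless epoxidation; C15/C16 from an Evans syn‑glycolate aldol; C17/C18 from ring‑controlled anti addition to the dihydrofuran; C4/C5 from Brown (Z)‑crotylboration; C24 from (S)‑citramalic acid; 6E by Horner–Wadsworth–Emmons, 2E by RCM, 21Z by Wittig.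

Key step: step 12

Step 1
Reactants: 1 but-3-yn-1-ol
Product: 2 tert-butyl(but-3-yn-1-yloxy)diphenylsilane
Conditions: TBDPSCl, imidazole, CH2Cl2, 0 °C → rt
Reagents that add atoms: tert-butyl(chloro)diphenylsilane, CC(C)(C)[Si](Cl)(c1ccccc1)c1ccccc1
Why: Silylation of a primary alcohol; the bulky, weakly basic silyl ether is chosen because it should neither migrate under the alkoxide conditions of step 5 nor act as an internal nucleophile in step 18.

Step 2
Reactants: 2 tert-butyl(but-3-yn-1-yloxy)diphenylsilane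
Product: 4 (E)-5-(tert-butyldiphenylsilyloxy)-3-methylpent-2-en-1-ol, via alkenyldimethylalane 3 (not isolated)
Conditions: AlMe3, Cp2ZrCl2 (25 mol %), CH2Cl2, 0 °C → rt; then n-BuLi, (CH2O)n, THF, −30 °C → rt
Reagents that add atoms: trimethylaluminium, C[Al](C)C; formaldehyde (from paraformaldehyde), C=O
Why: Negishi carboalumination adds methyl and aluminium syn across the alkyne with aluminium at the terminus, and the derived alanate is hydroxymethylated with retention, so the trisubstituted alkene is E.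

Step 3
Reactants: 4 (E)-5-(tert-butyldiphenylsilyloxy)-3-methylpent-2-en-1-ol
Product: 5 [(2R,3R)-3-[2-(tert-butyldiphenylsilyloxy)ethyl]-3-methyloxiran-2-yl]methanol
Conditions: Ti(OiPr)4 (10 mol %), D-(−)-diethyl tartrate (12 mol %), t-BuOOH, 4 Å MS, CH2Cl2, −20 °C
Reagents that add atoms: tert-butyl hydroperoxide, CC(C)(C)OO
Why: Sharpless asymmetric epoxidation of an E allylic alcohol; the D-(−)-tartrate catalyst delivers oxygen to the enantioface that gives the (2R,3R) epoxide, whose tertiary carbon becomes C19 (R).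

Step 4
Reactants: 5 [(2R,3R)-3-[2-(tert-butyldiphenylsilyloxy)ethyl]-3-methyloxiran-2-yl]methanol
Product: 7 (3R)-5-(tert-butyldiphenylsilyloxy)-3-methylpent-1-en-3-ol, via epoxy iodide 6 (not isolated)
Conditions: I2, PPh3, imidazole, THF, 0 °C; then Zn, AcOH, EtOH, 50 °C
Reagents that add atoms: none
Why: Appel-type iodination followed by zinc-induced reductive elimination of the epoxy iodide breaks only the secondary C–O bond, so the tertiary C–O bond and its configuration are kept and the transposed tertiary allylic alcohol results.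

Step 5
Reactants: 7 (3R)-5-(tert-butyldiphenylsilyloxy)-3-methylpent-1-en-3-ol
Product: 8 2-{[(3R)-5-(tert-butyldiphenylsilyloxy)-3-methylpent-1-en-3-yl]oxy}acetic acid
Conditions: NaH, BrCH2CO2H, THF, 0 → 65 °C
Reagents that add atoms: bromoacetic acid, OC(=O)CBr
Why: Williamson etherification of the tertiary sodium alkoxide with sodium bromoacetate, an electrophile that cannot eliminate; C19 is not touched.

Step 6
Reactants: 8 2-{[(3R)-5-(tert-butyldiphenylsilyloxy)-3-methylpent-1-en-3-yl]oxy}acetic acid; 9 (4R)-4-benzyl-1,3-oxazolidin-2-one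
Product: 11 (4R)-4-benzyl-3-(2-{[(3R)-5-(tert-butyldiphenylsilyloxy)-3-methylpent-1-en-3-yl]oxy}acetyl)-1,3-oxazolidin-2-one, via mixed pivalic anhydride 10 (not isolated)
Conditions: PivCl, Et3N, THF, −20 °C; then 9, LiCl, rt
Reagents that add atoms: none
Why: N-Acylation of the oxazolidinone through the mixed pivalic anhydride under LiCl/Et3N activation, a standard imide synthesis.

Step 7
Reactants: 11 glycolyl imide; 12 (S)-citronellal
Product: 14 (4R)-4-benzyl-3-[(2R,3S,5S)-2-{[(3R)-5-(tert-butyldiphenylsilyloxy)-3-methylpent-1-en-3-yl]oxy}-3-hydroxy-5,9-dimethyldec-8-enoyl]-1,3-oxazolidin-2-one, via dibutylboron enolate 13 (not isolated)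
Conditions: Bu2BOTf, Et3N, CH2Cl2, −78 → 0 °C; then 12, −78 → 0 °C; H2O2, MeOH, pH 7 buffer, 0 °C
Reagents that add atoms: none
Why: Evans boron aldol: the Z enolate reacts through a closed chair transition state on the face away from the benzyl group of the (R)-auxiliary, which should give the syn adduct with C16 (R at this stage) and C15 (S) as in the target.

Step 8
Reactants: 14 syn-aldol adduct
Product: 15 the C15 methyl ether of 14 (3-methoxy in place of 3-hydroxy)
Conditions: Me3OBF4, 1,8-bis(dimethylamino)naphthalene, CH2Cl2, 0 °C → rt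
Reagents that add atoms: trimethyloxonium tetrafluoroborate, C[O+](C)C.F[B-](F)(F)F
Why: O-Methylation with an oxonium salt and a non-nucleophilic base avoids alkoxide formation and therefore retro-aldol cleavage or epimerisation.

Step 9
Reactants: 15 methyl ether imide
Product: 16 (2S,3S,5S)-2-{[(3R)-5-(tert-butyldiphenylsilyloxy)-3-methylpent-1-en-3-yl]oxy}-3-methoxy-5,9-dimethyldec-8-en-1-ol
Conditions: LiBH4, MeOH, THF, 0 °C
Reagents that add atoms: none
Why: Reductive cleavage of the N-acyl oxazolidinone gives the primary alcohol and returns the auxiliary; no stereocentre is affected (the descriptor at C16 changes only through priorities).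

Step 10
Reactants: 16 primary alcohol
Product: 17 (2R,3S,5S)-2-{[(3R)-5-(tert-butyldiphenylsilyloxy)-3-methylpent-1-en-3-yl]oxy}-3-methoxy-5,9-dimethyldec-8-enal
Conditions: Dess–Martin periodinane, NaHCO3, CH2Cl2, 0 °C → rt
Reagents that add atoms: none
Why: Buffered Dess–Martin oxidation should give the α-alkoxy aldehyde without epimerisation at C16; it is used at once.

Step 11
Reactants: 17 α-alkoxy aldehyde
Product: 18 tert-butyl{[(3R)-3-{[(3S,4S,6S)-4-methoxy-6,10-dimethylundeca-1,9-dien-3-yl]oxy}-3-methylpent-4-en-1-yl]oxy}diphenylsilane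
Conditions: Ph3PCH3Br, KN(SiMe3)2, THF, 0 °C; then 17, −78 → 0 °C
Reagents that add atoms: methylenetriphenylphosphorane (from methyltriphenylphosphonium bromide), C=P(c1ccccc1)(c1ccccc1)c1ccccc1
Why: Wittig methylenation at low temperature installs the second vinyl group (C17=CH2) faster than the aldehyde can epimerise or eliminate methoxide.

Step 12
Reactants: 18 bis-allylic ether (triene)
Product: 19 (2S,5R)-5-[2-(tert-butyldiphenylsilyloxy)ethyl]-2-[(1S,3S)-1-methoxy-3,7-dimethyloct-6-en-1-yl]-5-methyl-2,5-dihydrofuran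
Conditions: second-generation Grubbs catalyst (H2IMes)(PCy3)Cl2Ru=CHPh (3 mol %), CH2Cl2 (0.02 M), 40 °C
Reagents that add atoms: none
Why: Ring-closing olefin metathesis: the ruthenium benzylidene exchanges onto one monosubstituted vinyl group of 18 by [2+2] cycloaddition and cycloreversion, the new alkylidene adds to the second vinyl group, and collapse of that ruthenacyclobutane forms the C17=C18 double bond and releases ethylene, which drives the reaction. The closest known reaction type is the metathesis of bis-allylic ethers to 2,5-dihydrofurans, which tolerates a fully substituted carbinol carbon next to the alkene. The only ring closed is the five-membered oxacycle O1–C16–C17–C18–C19, formed from two vinyl groups joined 1,3 across the ether oxygen, so both new sp2 carbons are in the ring and the alkene is necessarily cis. No stereocentre is formed: C16 (step 7) and C19 (step 3) are untouched, so the ring is born with its side chain and the C19 methyl cis, and these two centres then steer the anti addition of step 18 that makes C17 and C18 stereogenic. The step needs chemoselectivity for the two vinyl groups over the remote trisubstituted alkene and cyclisation over oligomerisation; the first is secured because the isopropylidene alkene is a poor metathesis partner that could only close a medium ring, the second by the quaternary C19, which biases the diene toward the cyclising conformer.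

Step 13
Reactants: 19 dihydrofuran
Product: 21 (4S,6S)-6-{(2S,5R)-5-[2-(tert-butyldiphenylsilyloxy)ethyl]-5-methyl-2,5-dihydrofuran-2-yl}-6-methoxy-4-methylhexanal, via epoxide 20 (not isolated)
Conditions: mCPBA, NaHCO3, CH2Cl2, −20 °C; then H5IO6, THF/H2O, 0 °C
Reagents that add atoms: meta-chloroperoxybenzoic acid, OOC(=O)c1cccc(Cl)c1; water, O
Why: Prilezhaev epoxidation should select the electron-rich trisubstituted alkene over the dihydrofuran alkene (deactivated by two allylic oxygens), and periodic acid then cleaves the epoxide through its diol to the C10 aldehyde and acetone.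

Step 14
Reactants: 21 C10 aldehyde; 22 L-serine methyl ester hydrochloride
Product: 25 methyl 2-[(3S,5S)-5-{(2S,5R)-5-[2-(tert-butyldiphenylsilyloxy)ethyl]-5-methyl-2,5-dihydrofuran-2-yl}-5-methoxy-3-methylpentyl]-1,3-oxazole-4-carboxylate, via oxazolidine 23 (not isolated), via oxazoline 24 (not isolated)
Conditions: 22, Et3N, MgSO4, CH2Cl2, rt; then BrCCl3, DBU, 0 °C → rt
Reagents that add atoms: none
Why: Condensation gives an oxazolidine that BrCCl3/DBU dehydrogenates twice to the 2,4-disubstituted oxazole, a known one-pot aldehyde-to-oxazole method; the serine stereocentre is lost on aromatisation.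

Step 15
Reactants: 25 oxazole methyl ester
Product: 27 the 4-acetyl oxazole (COCH3 in place of CO2Me in 25), via Weinreb amide 26 (not isolated)
Conditions: MeNHOMe·HCl, iPrMgCl, THF, −20 °C; then MeMgBr, 0 °C
Reagents that add atoms: methylmagnesium bromide, C[Mg]Br
Why: Weinreb ketone synthesis in one pot: the magnesium amide converts the ester into the N-methoxy-N-methylamide, whose chelated adduct with MeMgBr collapses to the methyl ketone only on work-up.

Step 16
Reactants: 27 methyl ketone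
Product: 28 (E)-N-methoxy-N-methyl-3-(oxazol-4-yl)but-2-enamide (the oxazole carries the C11–C21 chain of 25 at C2)
Conditions: (EtO)2P(O)CH2C(O)N(OMe)Me, NaH, THF, 0 → 50 °C
Reagents that add atoms: diethyl [2-(methoxy(methyl)amino)-2-oxoethyl]phosphonate, CCOP(=O)(CC(=O)N(C)OC)OCC
Why: Horner–Wadsworth–Emmons olefination of the heteroaryl methyl ketone should favour the E trisubstituted alkene (oxazole trans to the carbonyl), and any minor Z isomer is removed by chromatography.

Step 17
Reactants: 28 unsaturated Weinreb amide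
Product: 29 (E)-3-(oxazol-4-yl)but-2-enal (same C2 chain; C5 is now the aldehyde)
Conditions: iBu2AlH, THF, −78 °C
Reagents that add atoms: none
Why: Hydride reduction of a Weinreb amide stops at the chelated tetrahedral intermediate and gives the aldehyde on work-up; nothing else in 28 is reducible under these conditions.

Step 18
Reactants: 29 enal with the dihydrofuran
Product: 30 (2R,3R,4S,5R)-4-bromo-5-[2-(tert-butyldiphenylsilyloxy)ethyl]-2-[(1S,3S)-1-methoxy-3-methyl-5-{4-[(E)-4-oxobut-2-en-2-yl]-1,3-oxazol-2-yl}pentyl]-5-methyltetrahydrofuran-3-yl prop-2-enoate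
Conditions: NBS, acrylic acid (20 equiv), CH2Cl2, 0 °C → rt, dark
Reagents that add atoms: N-bromosuccinimide, O=C1CCC(=O)N1Br; acrylic acid, C=CC(=O)O
Why: Intermolecular bromo-acyloxylation: bromonium formation is reversible and only the bromonium on the face of the C16 chain and C19 methyl can be opened by acrylic acid at C17 (the non-neopentyl carbon) anti to the C16 substituent, which should give 17R and 18S, while the enal alkene and acrylic acid are too electron-poor to react with NBS.

Step 19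
Reactants: 30 bromo acrylate enal
Product: 31 the homoallylic alcohol in which the oxazole C4 substituent is (2E,4R,5S)-4-hydroxy-5-methylhepta-2,6-dien-2-yl (rest as 30)
Conditions: (Z)-but-2-ene, KOtBu, n-BuLi, THF, −78 → −45 °C; (+)-Ipc2BOMe, −78 °C; BF3·OEt2; then 30, −78 °C; HOCH2CH2NH2 work-up
Reagents that add atoms: (Z)-but-2-ene, C/C=C\C, delivered as (Z)-but-2-enyldiisopinocampheylborane, C/C=C\CB(C1CC2CC(C1C)C2(C)C)C1CC2CC(C1C)C2(C)C
Why: Brown crotylboration: the Z reagent reacts through a chair transition state to give the syn product, and the isopinocampheyl groups from (+)-Ipc2BOMe select the aldehyde face that should give 5R and hence 4S; the borane adds to the aldehyde only, not to the acrylate.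

Step 20
Reactants: 31 acrylate with terminal vinyl group
Product: 32 macrolactone (2E,4S,5R,6E,13S,15S,16R,17R,18S,19R) with free C5 hydroxyl and a 2-(tert-butyldiphenylsilyloxy)ethyl group on C19
Conditions: second-generation Hoveyda–Grubbs catalyst (H2IMes)Cl2Ru(=CH-2-iPrOC6H4) (10 mol %), toluene (1 mM), 80 °C
Reagents that add atoms: none
Why: Macrocyclic ring-closing metathesis between the terminal vinyl group and the acrylate under high dilution closes the lactone ring at C2=C3 as the E enoate; the trisubstituted C6=C7 alkene does not take part.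

Step 21
Reactants: 32 silyl-protected macrolactone
Product: 33 the C5,C21 diol (2-hydroxyethyl on C19)
Conditions: Bu4NF, AcOH, THF, 0 °C → rt
Reagents that add atoms: none
Why: Buffered fluoride desilylation of the primary silyl ether; the bromide cannot eliminate because H17 is cis to Br and C19 is quaternary.

Step 22
Reactants: 33 diol
Product: 34 the C21 aldehyde with free C5 hydroxyl (CH2CHO on C19)
Conditions: TEMPO (10 mol %), PhI(OAc)2, CH2Cl2, rt
Reagents that add atoms: none
Why: Oxoammonium-mediated oxidation is selective for the unhindered primary alcohol over the hindered secondary allylic C5 hydroxyl and stops at the aldehyde.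

Step 23
Reactants: 35 (S)-citramalic acid
Product: 36 2-[(4S)-2,2,4-trimethyl-5-oxo-1,3-dioxolan-4-yl]acetic acid
Conditions: 2,2-dimethoxypropane, p-TsOH (cat.), rt
Reagents that add atoms: 2,2-dimethoxypropane, COC(C)(C)OC
Why: Acid-catalysed acetonide formation engages the α-hydroxy acid as the five-membered dioxolanone, protecting the tertiary hydroxyl and its carboxyl together and leaving the distal carboxyl free; C24 is not involved.

Step 24
Reactants: 36 dioxolanone acid
Product: 37 (5S)-5-(2-hydroxyethyl)-2,2,5-trimethyl-1,3-dioxolan-4-one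
Conditions: BH3·THF, THF, 0 °C → rt; MeOH quench
Reagents that add atoms: none
Why: Borane reduces the free carboxylic acid much faster than the dioxolanone ester.

Step 25
Reactants: 37 primary alcohol
Product: 38 (5S)-5-(2-iodoethyl)-2,2,5-trimethyl-1,3-dioxolan-4-one
Conditions: I2, PPh3, imidazole, CH2Cl2, 0 °C → rt
Reagents that add atoms: iodine, II
Why: Appel-type iodination of a primary alcohol under neutral conditions that leave the dioxolanone intact.

Step 26
Reactants: 38 iodide
Product: 39 triphenyl{2-[(4S)-2,2,4-trimethyl-5-oxo-1,3-dioxolan-4-yl]ethyl}phosphonium iodide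
Conditions: PPh3, MeCN, 80 °C
Reagents that add atoms: triphenylphosphine, c1ccc(cc1)P(c1ccccc1)c1ccccc1
Why: SN2 quaternisation of triphenylphosphine by an unhindered primary iodide.

Step 27
Reactants: 34 hydroxy aldehyde; 39 phosphonium iodide
Product: 41 the target with its C24 hydroxyl and C25 carboxyl tied as the acetonide (dioxolanone) and a 21Z alkene, via phosphorus ylide 40 (not isolated)
Conditions: 39, NaN(SiMe3)2, THF, −78 → 0 °C; then 34, −78 °C → rt
Reagents that add atoms: none
Why: Wittig olefination with a non-stabilised ylide under salt-free conditions gives the Z alkene through kinetic cis-oxaphosphetane formation; an extra equivalent of ylide covers the free C5 hydroxyl.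

Step 28
Reactants: 41 dioxolanone-protected macrolide
Product: 42 the target (4S,5R,13S,15S,16R,17R,18S,19R,24S; 2E,6E,21Z)
Conditions: AcOH/THF/H2O (3:1:1), 40 °C
Reagents that add atoms: water, O
Why: Mild aqueous acid hydrolyses the acylal-type dioxolanone to the tertiary α-hydroxy acid and acetone without opening the macrolactone or ionising the allylic alcohol.

**Compound list**

1 | but-3-yn-1-ol | C#CCCO | starting material
2 | tert-butyl(but-3-yn-1-yloxy)diphenylsilane | C#CCCO[Si](c1ccccc1)(c1ccccc1)C(C)(C)C | intermediate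
3 | (E)-[4-(tert-butyldiphenylsilyloxy)-2-methylbut-1-en-1-yl]dimethylalane | C[Al](C)/C=C(\C)CCO[Si](c1ccccc1)(c1ccccc1)C(C)(C)C | intermediate (not isolated)
4 | (E)-5-(tert-butyldiphenylsilyloxy)-3-methylpent-2-en-1-ol | OC/C=C(\C)CCO[Si](c1ccccc1)(c1ccccc1)C(C)(C)C | intermediate
5 | [(2R,3R)-3-[2-(tert-butyldiphenylsilyloxy)ethyl]-3-methyloxiran-2-yl]methanol | C[C@]1(CCO[Si](c2ccccc2)(c2ccccc2)C(C)(C)C)O[C@@H]1CO | intermediate
6 | (2S,3R)-3-[2-(tert-butyldiphenylsilyloxy)ethyl]-2-(iodomethyl)-3-methyloxirane | C[C@]1(CCO[Si](c2ccccc2)(c2ccccc2)C(C)(C)C)O[C@@H]1CI | intermediate (not isolated)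
7 | (3R)-5-(tert-butyldiphenylsilyloxy)-3-methylpent-1-en-3-ol | O[C@](C)(CCO[Si](c1ccccc1)(c1ccccc1)C(C)(C)C)C=C | intermediate
8 | 2-{[(3R)-5-(tert-butyldiphenylsilyloxy)-3-methylpent-1-en-3-yl]oxy}acetic acid | OC(=O)CO[C@](C)(CCO[Si](c1ccccc1)(c1ccccc1)C(C)(C)C)C=C | intermediate
9 | (4R)-4-benzyl-1,3-oxazolidin-2-one | O=C1N[C@H](Cc2ccccc2)CO1 | starting material
10 | mixed anhydride of acid 8 with pivalic acid | CC(C)(C)C(=O)OC(=O)CO[C@](C)(CCO[Si](c1ccccc1)(c1ccccc1)C(C)(C)C)C=C | intermediate (not isolated)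
11 | (4R)-4-benzyl-3-(2-{[(3R)-5-(tert-butyldiphenylsilyloxy)-3-methylpent-1-en-3-yl]oxy}acetyl)-1,3-oxazolidin-2-one | O=C(CO[C@](C)(CCO[Si](c1ccccc1)(c1ccccc1)C(C)(C)C)C=C)N1C(=O)OC[C@H]1Cc1ccccc1 | intermediate
12 | (S)-citronellal, (3S)-3,7-dimethyloct-6-enal | CC(C)=CCC[C@H](C)CC=O | starting material
13 | (Z)-dibutylboron enolate of imide 11 | CCCCB(CCCC)O/C(=C\O[C@](C)(CCO[Si](c1ccccc1)(c1ccccc1)C(C)(C)C)C=C)N1C(=O)OC[C@H]1Cc1ccccc1 | intermediate (not isolated)
14 | (4R)-4-benzyl-3-[(2R,3S,5S)-2-{[(3R)-5-(tert-butyldiphenylsilyloxy)-3-methylpent-1-en-3-yl]oxy}-3-hydroxy-5,9-dimethyldec-8-enoyl]-1,3-oxazolidin-2-one | CC(C)=CCC[C@H](C)C[C@H](O)[C@@H](O[C@](C)(CCO[Si](c1ccccc1)(c1ccccc1)C(C)(C)C)C=C)C(=O)N1C(=O)OC[C@H]1Cc1ccccc1 | intermediate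
15 | 3-O-methyl ether of 14 (C15 OMe) | CC(C)=CCC[C@H](C)C[C@H](OC)[C@@H](O[C@](C)(CCO[Si](c1ccccc1)(c1ccccc1)C(C)(C)C)C=C)C(=O)N1C(=O)OC[C@H]1Cc1ccccc1 | intermediate
16 | (2S,3S,5S)-2-{[(3R)-5-(tert-butyldiphenylsilyloxy)-3-methylpent-1-en-3-yl]oxy}-3-methoxy-5,9-dimethyldec-8-en-1-ol | CC(C)=CCC[C@H](C)C[C@H](OC)[C@@H](O[C@](C)(CCO[Si](c1ccccc1)(c1ccccc1)C(C)(C)C)C=C)CO | intermediate
17 | (2R,3S,5S)-2-{[(3R)-5-(tert-butyldiphenylsilyloxy)-3-methylpent-1-en-3-yl]oxy}-3-methoxy-5,9-dimethyldec-8-enal | CC(C)=CCC[C@H](C)C[C@H](OC)[C@@H](O[C@](C)(CCO[Si](c1ccccc1)(c1ccccc1)C(C)(C)C)C=C)C=O | intermediate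
18 | tert-butyl{[(3R)-3-{[(3S,4S,6S)-4-methoxy-6,10-dimethylundeca-1,9-dien-3-yl]oxy}-3-methylpent-4-en-1-yl]oxy}diphenylsilane | CC(C)=CCC[C@H](C)C[C@H](OC)[C@@H](O[C@](C)(CCO[Si](c1ccccc1)(c1ccccc1)C(C)(C)C)C=C)C=C | intermediate
19 | (2S,5R)-5-[2-(tert-butyldiphenylsilyloxy)ethyl]-2-[(1S,3S)-1-methoxy-3,7-dimethyloct-6-en-1-yl]-5-methyl-2,5-dihydrofuran | CC(C)=CCC[C@H](C)C[C@H](OC)[C@H]1O[C@](C)(CCO[Si](c2ccccc2)(c2ccccc2)C(C)(C)C)C=C1 | intermediate
20 | 6,7-epoxide of the octenyl chain of 19 (both epimers at the epoxide CH) | CC1(C)OC1CC[C@H](C)C[C@H](OC)[C@H]1O[C@](C)(CCO[Si](c2ccccc2)(c2ccccc2)C(C)(C)C)C=C1 | intermediate (not isolated)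
21 | (4S,6S)-6-{(2S,5R)-5-[2-(tert-butyldiphenylsilyloxy)ethyl]-5-methyl-2,5-dihydrofuran-2-yl}-6-methoxy-4-methylhexanal | O=CCC[C@H](C)C[C@H](OC)[C@H]1O[C@](C)(CCO[Si](c2ccccc2)(c2ccccc2)C(C)(C)C)C=C1 | intermediate
22 | L-serine methyl ester hydrochloride | Cl.COC(=O)[C@@H](N)CO | starting material
23 | methyl (4S)-2-substituted 1,3-oxazolidine-4-carboxylate from 21 (both C2 epimers) | COC(=O)[C@@H]1COC(CC[C@H](C)C[C@H](OC)[C@H]2O[C@](C)(CCO[Si](c3ccccc3)(c3ccccc3)C(C)(C)C)C=C2)N1 | intermediate (not isolated)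
24 | methyl (4S)-2-substituted 4,5-dihydro-1,3-oxazole-4-carboxylate | COC(=O)[C@@H]1COC(CC[C@H](C)C[C@H](OC)[C@H]2O[C@](C)(CCO[Si](c3ccccc3)(c3ccccc3)C(C)(C)C)C=C2)=N1 | intermediate (not isolated)
25 | methyl 2-[(3S,5S)-5-{(2S,5R)-5-[2-(tert-butyldiphenylsilyloxy)ethyl]-5-methyl-2,5-dihydrofuran-2-yl}-5-methoxy-3-methylpentyl]-1,3-oxazole-4-carboxylate | COC(=O)c1coc(CC[C@H](C)C[C@H](OC)[C@H]2O[C@](C)(CCO[Si](c3ccccc3)(c3ccccc3)C(C)(C)C)C=C2)n1 | intermediate
26 | N-methoxy-N-methyl amide corresponding to ester 25 | CON(C)C(=O)c1coc(CC[C@H](C)C[C@H](OC)[C@H]2O[C@](C)(CCO[Si](c3ccccc3)(c3ccccc3)C(C)(C)C)C=C2)n1 | intermediate (not isolated)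
27 | 4-acetyl oxazole corresponding to 25 | CC(=O)c1coc(CC[C@H](C)C[C@H](OC)[C@H]2O[C@](C)(CCO[Si](c3ccccc3)(c3ccccc3)C(C)(C)C)C=C2)n1 | intermediate
28 | (E)-N-methoxy-N-methyl-3-(2-substituted oxazol-4-yl)but-2-enamide | CON(C)C(=O)/C=C(\C)c1coc(CC[C@H](C)C[C@H](OC)[C@H]2O[C@](C)(CCO[Si](c3ccccc3)(c3ccccc3)C(C)(C)C)C=C2)n1 | intermediate
29 | (E)-3-(2-substituted oxazol-4-yl)but-2-enal | O=C/C=C(\C)c1coc(CC[C@H](C)C[C@H](OC)[C@H]2O[C@](C)(CCO[Si](c3ccccc3)(c3ccccc3)C(C)(C)C)C=C2)n1 | intermediate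
30 | (2R,3R,4S,5R)-4-bromo-5-[2-(tert-butyldiphenylsilyloxy)ethyl]-2-[(1S,3S)-1-methoxy-3-methyl-5-{4-[(E)-4-oxobut-2-en-2-yl]-1,3-oxazol-2-yl}pentyl]-5-methyltetrahydrofuran-3-yl prop-2-enoate | O=C/C=C(\C)c1coc(CC[C@H](C)C[C@H](OC)[C@H]2O[C@](C)(CCO[Si](c3ccccc3)(c3ccccc3)C(C)(C)C)[C@@H](Br)[C@@H]2OC(=O)C=C)n1 | intermediate
31 | as 30 with a (2E,4R,5S)-4-hydroxy-5-methylhepta-2,6-dien-2-yl group on oxazole C4 | C=C[C@H](C)[C@@H](O)/C=C(\C)c1coc(CC[C@H](C)C[C@H](OC)[C@H]2O[C@](C)(CCO[Si](c3ccccc3)(c3ccccc3)C(C)(C)C)[C@@H](Br)[C@@H]2OC(=O)C=C)n1 | intermediate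
32 | macrolactone with free C5 hydroxyl and C21 O-TBDPS | CO[C@H]1C[C@@H](C)CCc2nc(co2)/C(C)=C/[C@H](O)[C@@H](C)/C=C/C(=O)O[C@@H]2[C@@H]1O[C@](C)(CCO[Si](c1ccccc1)(c1ccccc1)C(C)(C)C)[C@H]2Br | intermediate
33 | macrolactone C5,C21 diol | CO[C@H]1C[C@@H](C)CCc2nc(co2)/C(C)=C/[C@H](O)[C@@H](C)/C=C/C(=O)O[C@@H]2[C@@H]1O[C@](C)(CCO)[C@H]2Br | intermediate
34 | macrolactone C21 aldehyde | CO[C@H]1C[C@@H](C)CCc2nc(co2)/C(C)=C/[C@H](O)[C@@H](C)/C=C/C(=O)O[C@@H]2[C@@H]1O[C@](C)(CC=O)[C@H]2Br | intermediate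
35 | (S)-citramalic acid | OC(=O)C[C@](C)(O)C(=O)O | starting material
36 | 2-[(4S)-2,2,4-trimethyl-5-oxo-1,3-dioxolan-4-yl]acetic acid | OC(=O)C[C@]1(C)OC(C)(C)OC1=O | intermediate
37 | (5S)-5-(2-hydroxyethyl)-2,2,5-trimethyl-1,3-dioxolan-4-one | OCC[C@]1(C)OC(C)(C)OC1=O | intermediate
38 | (5S)-5-(2-iodoethyl)-2,2,5-trimethyl-1,3-dioxolan-4-one | ICC[C@]1(C)OC(C)(C)OC1=O | intermediate
39 | triphenyl{2-[(4S)-2,2,4-trimethyl-5-oxo-1,3-dioxolan-4-yl]ethyl}phosphonium iodide | [I-].c1ccccc1[P+](c1ccccc1)(c1ccccc1)CC[C@]1(C)OC(C)(C)OC1=O | intermediate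
40 | ylide of 39 | c1ccccc1P(c1ccccc1)(c1ccccc1)=CC[C@]1(C)OC(C)(C)OC1=O | intermediate (not isolated)
41 | target protected as the C24/C25 acetonide (dioxolanone) | CO[C@H]1C[C@@H](C)CCc2nc(co2)/C(C)=C/[C@H](O)[C@@H](C)/C=C/C(=O)O[C@@H]2[C@@H]1O[C@](C)(C/C=C\C[C@]1(C)OC(C)(C)OC1=O)[C@H]2Br | intermediate
42 | CNP0163177.2 | CO[C@H]1C[C@@H](C)CCc2nc(co2)/C(C)=C/[C@H](O)[C@@H](C)/C=C/C(=O)O[C@@H]2[C@@H]1O[C@](C)(C/C=C\C[C@](C)(O)C(=O)O)[C@H]2Br | target

**Count**

Total steps: 28. Longest linear sequence: 24 steps (steps 1–22, 27 and 28).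

**Steps most likely to fail**

Step 18 (bromo-acyloxylation). What may go wrong: the bromonium on the more open face may be captured before it reverts, the acid may open it at C18 instead of C17, or capture by acrylic acid may be too slow to compete with other bromination. The fallback sets out from 29 and comes back at 30. syn-Dihydroxylation of the dihydrofuran alkene (OsO4, N-methylmorpholine N-oxide, acetone/H2O) should occur mainly on the face opposite the C16 side chain and give the cis-diol F1. The less hindered C17 hydroxyl is acylated with acryloyl chloride and collidine at −78 °C to give the hydroxy acrylate F2. The remaining C18 hydroxyl is converted into the triflate F3 (Tf2O, pyridine) and displaced by Bu4NBr with inversion. The cis acrylate cannot participate from the rear, so this gives 30 with Br trans to the ester.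

Step 20 (macrocyclic RCM). What may go wrong: slow closure between the electron-poor acrylate and the allylically branched vinyl group, leading to oligomerisation or catalyst decay. The fallback sets out from 29 and comes back at 33; it closes the same C2=C3 bond by olefination instead.
- Bromo-acyloxylation with diethylphosphonoacetic acid in place of acrylic acid gives the bromo phosphonoacetate F4.
- An Evans syn-aldol with the dibutylboron enolate of (4R)-4-benzyl-3-propionyl-1,3-oxazolidin-2-one sets C4 and C5 and gives the adduct F5.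
- Et3SiOTf/2,6-lutidine gives the silyl ether F6.
- LiBH4/MeOH cleaves the imide (faster than the hindered phosphonoacetate) to the primary alcohol F7.
- Dess–Martin oxidation gives the aldehyde F8.
- Intramolecular Horner–Wadsworth–Emmons reaction (LiCl, iPr2NEt, MeCN, high dilution) gives the doubly silylated macrolactone F9.
- Bu4NF/AcOH removes both silyl groups and gives 33.

Step 22 (oxidation next to a free allylic alcohol, feeding the late Wittig). What may go wrong: over-oxidation at C5, or β-elimination of the ring oxygen from the β-alkoxy aldehyde under the basic ylide conditions of step 27. The fallback sets out from 33 and comes back at 41 by reversing the polarity of the Wittig reaction. Selective iodination of the primary hydroxyl (I2, PPh3, imidazole) gives the macrocyclic iodide F10. PPh3 in MeCN gives the macrocyclic phosphonium iodide F11. Its ylide is made with NaN(SiMe3)2, with one extra equivalent for the C5 hydroxyl, and is condensed with the dioxolanone aldehyde F12, which is made from alcohol 37 by Dess–Martin oxidation. This gives 41 with the same Z alkene.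

Further compounds
F1 | step 18 | cis-C17,C18-diol of 29 (both hydroxyls trans to the C16 side chain) | O=C/C=C(\C)c1coc(CC[C@H](C)C[C@H](OC)[C@H]2O[C@](C)(CCO[Si](c3ccccc3)(c3ccccc3)C(C)(C)C)[C@H](O)[C@@H]2O)n1
F2 | step 18 | C17 acrylate of diol F1 with free C18 hydroxyl | O=C/C=C(\C)c1coc(CC[C@H](C)C[C@H](OC)[C@H]2O[C@](C)(CCO[Si](c3ccccc3)(c3ccccc3)C(C)(C)C)[C@H](O)[C@@H]2OC(=O)C=C)n1
F3 | step 18 | C18 triflate of F2 | O=C/C=C(\C)c1coc(CC[C@H](C)C[C@H](OC)[C@H]2O[C@](C)(CCO[Si](c3ccccc3)(c3ccccc3)C(C)(C)C)[C@H](OS(=O)(=O)C(F)(F)F)[C@@H]2OC(=O)C=C)n1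
F4 | step 20 | analogue of 30 with a diethylphosphonoacetate at C17 | O=C/C=C(\C)c1coc(CC[C@H](C)C[C@H](OC)[C@H]2O[C@](C)(CCO[Si](c3ccccc3)(c3ccccc3)C(C)(C)C)[C@@H](Br)[C@@H]2OC(=O)CP(=O)(OCC)OCC)n1
F5 | step 20 | Evans syn-aldol adduct of F4 (C4, C5 as in the target; C3 as the N-acyl oxazolidinone) | O=C(N1C(=O)OC[C@H]1Cc1ccccc1)[C@H](C)[C@@H](O)/C=C(\C)c1coc(CC[C@H](C)C[C@H](OC)[C@H]2O[C@](C)(CCO[Si](c3ccccc3)(c3ccccc3)C(C)(C)C)[C@@H](Br)[C@@H]2OC(=O)CP(=O)(OCC)OCC)n1
F6 | step 20 | C5 triethylsilyl ether of F5 | O=C(N1C(=O)OC[C@H]1Cc1ccccc1)[C@H](C)[C@@H](O[Si](CC)(CC)CC)/C=C(\C)c1coc(CC[C@H](C)C[C@H](OC)[C@H]2O[C@](C)(CCO[Si](c3ccccc3)(c3ccccc3)C(C)(C)C)[C@@H](Br)[C@@H]2OC(=O)CP(=O)(OCC)OCC)n1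
F7 | step 20 | C3 primary alcohol from F6 | OC[C@H](C)[C@@H](O[Si](CC)(CC)CC)/C=C(\C)c1coc(CC[C@H](C)C[C@H](OC)[C@H]2O[C@](C)(CCO[Si](c3ccccc3)(c3ccccc3)C(C)(C)C)[C@@H](Br)[C@@H]2OC(=O)CP(=O)(OCC)OCC)n1
F8 | step 20 | C3 aldehyde from F7 | O=C[C@H](C)[C@@H](O[Si](CC)(CC)CC)/C=C(\C)c1coc(CC[C@H](C)C[C@H](OC)[C@H]2O[C@](C)(CCO[Si](c3ccccc3)(c3ccccc3)C(C)(C)C)[C@@H](Br)[C@@H]2OC(=O)CP(=O)(OCC)OCC)n1
F9 | step 20 | macrolactone with C5 O-triethylsilyl and C21 O-TBDPS | CO[C@H]1C[C@@H](C)CCc2nc(co2)/C(C)=C/[C@H](O[Si](CC)(CC)CC)[C@@H](C)/C=C/C(=O)O[C@@H]2[C@@H]1O[C@](C)(CCO[Si](c1ccccc1)(c1ccccc1)C(C)(C)C)[C@H]2Br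
F10 | step 22 | macrolactone C21 iodide (2-iodoethyl on C19) | CO[C@H]1C[C@@H](C)CCc2nc(co2)/C(C)=C/[C@H](O)[C@@H](C)/C=C/C(=O)O[C@@H]2[C@@H]1O[C@](C)(CCI)[C@H]2Br
F11 | step 22 | macrolactone C21 triphenylphosphonium iodide | [I-].CO[C@H]1C[C@@H](C)CCc2nc(co2)/C(C)=C/[C@H](O)[C@@H](C)/C=C/C(=O)O[C@@H]2[C@@H]1O[C@](C)(CC[P+](c1ccccc1)(c1ccccc1)c1ccccc1)[C@H]2Br
F12 | step 22 | 2-[(4S)-2,2,4-trimethyl-5-oxo-1,3-dioxolan-4-yl]acetaldehyde | O=CC[C@]1(C)OC(C)(C)OC1=O
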